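The constants of this flask have to be read from the two earlier runs, and I read two of them, counting everything in charges of electrophile.

| flask | electrophile | solid nucleophile | remark | time |
|---|---|---|---|---|
| larch | 0.10 M (fed, over 20 s) | 0.10 M | run made earlier |  |
| oak | 0.10 M (fed, over 20 s) | 0.40 M | run made earlier |  |
| flask | 0.10 M (fed, over 20 s) | 0.200 M |  | 20 min |

- larch (time / min: electrophile / %, target / %): 1.00: 75.2, 24.1; 1.33: 68.2, 32.3; 2.00: 59.6, 40.2; 3.00: 57.8, 43.7; 5.00: 55.3, 45.1; 8.00: 54.4, 44.3; 12.0: 55.2, 45.7
- oak (time / min: electrophile / %, target / %): 0.667: 85.2, 14.6; 2.00: 53.8, 46.6; 3.00: 38.0, 61.8; 5.00: 18.6, 81.8; 8.00: 6.1, 93.2; 10.0: 3.4, 97.6; 12.0: 1.3, 99.8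

(standard deviation of a reading: 0.5 percentage points)

- solid nucleophile is a solid; its amount is given per volume of the solution
- the numbers in the tables scatter by 0.5 percentage points (one standard deviation)
- on the list of suspects stand: 2 nucleophile -> self-condensation product; solid nucleophile <-> nucleophile; nucleophile + acid set free <-> protonated nucleophile; electrophile + nucleophile -> acid set free + target
- at the start none of the solid nucleophile is in solution
- the earlier runs do not show how much of nucleophile is bound; that part of a forecast is a guess

1. part of the electrophile that has reacted at 20 min
2. share of free nucleophile in free nucleophile and protonated nucleophile together, at 20 min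

The oak electrophile falls first order at 0.363 min⁻¹, a half-life of 1.91 min. The larch target levels off at 45.0%. Each target costs two nucleophile, one to react and one to take up the acid, so that larch charge lost 0.0993 by the knee near 2.00 min. This gives the drain, the fraction of a charge that self-condensation takes per minute before the knee: 0.0497 min⁻¹.

The flask holds 2.00 charges of solid nucleophile. Its feed of 20 s is short against the half-life, so I draw it on the oak slope. After 3 half-lives, at 5.73 min, the bill stands at 2.03, just past the charge. The solid nucleophile is therefore the limiting reagent, and I stop the bill at that time. The level is the charge less the drain, halved: 85.8%. The flat larch plateau suggests a small free share, but its size is a guess.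

The forecast says 88% (82% to 95%), that “the reaction stalls near 88%”, and 0.3% (0% to 4%) for the share; my level lies lower.

The flask gives 83.8% and 0.426%, both inside those ranges.

    2 nucleophile → self-condensation product (k = 0.0875 M⁻¹ s⁻¹)
    solid nucleophile ⇌ nucleophile, rate k2*(cs2 - [nucleophile]) while solid is left; crystals form when [nucleophile] > cs2 (solubility = 30.0 mM, k = 0.306 s⁻¹)
    nucleophile + acid set free ⇌ protonated nucleophile, settled at all times (K = 97000 M⁻¹)
    electrophile + nucleophile → acid set free + target (k = 0.211 M⁻¹ s⁻¹)

At 1.31 min, when the dissolving is half done, making target uses nucleophile 3.0 times as fast as self-condensation, and by 20.0 min the flask has lost 0.345 charges that way, against the 0.285 the drain allowed. On the neighbour flask with 0.050 M of solid nucleophile, the drain puts the level at 23.0%, and that flask gives 24.4%.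

The numbers in the tables are simulated for substances that don't exist, and the scatter is random.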